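**Retrosynthetic overview**

1. Numbering: rings A and C (O1, C2–C8a) are the 5,7-dihydroxychromanone and ring B (C1'–C6') is its C2 aryl group; rings D and E (double-primed atoms) are the 5-hydroxy-7-methoxychromanone joined through C8'' to C3'; ring F is the 4-hydroxyphenyl group on C2''.
2. Feature the plan rests on: in ring D the ring oxygen O1'' sits on C8a'', whose ortho carbons are C8'' (occupied by ring B) and C4a'' (free). C4a'' is also ortho to the C5'' oxygen and para to the C7'' methoxy group, so an acyl group tethered through O1''–C2''–C3'' has exactly one, strongly activated, carbon to attack.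
3. Disconnections, latest first: C2–C1' (catalyst-controlled conjugate addition of a ring B boronic acid to a ring A/C chromone); C4''–C4a'' (Friedel–Crafts cycloacylation of an (S)-3-aryl-3-aryloxypropanoic acid, ring E); C2''–O1'' (Mitsunobu inversion of an (R)-β-hydroxy ester); C8''–C3' (Negishi coupling of a ring D arylzinc with a ring B iodide).
4. Ring order: rings A, B, D and F are bought as arenes; ring C is built as a chromone in a side branch; ring E is closed on the D–B biaryl in the key step; the chromone is then joined to ring B, which makes ring C the second chromanone.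
5. Protecting groups: benzyl ethers on the C5'', C4', C5 and C7 oxygens (one final hydrogenolysis); an acetate on ring F, which keeps the C2'' benzylic carbon from ionising in the Mitsunobu and acid steps and is removed by acidic methanolysis.

Key step: step 11

Assumption: the palladium/pyridine–oxazoline catalyst is taken to attack chromones with the facial sense known for cyclic enones, so the (R)-ligand should give the (2S)-chromanone (the antipodal ligand is used if a model addition shows otherwise); the C8''–C3' axis is treated as freely rotating.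

**Route**

Step 1
Reactants: 1 benzene-1,3,5-triol
Product: 2 3,5-bis(methoxymethoxy)phenol
Conditions: MOMCl (2.0 equiv), i-Pr2NEt (2.2 equiv), DMF, 0 °C to rt; chromatography
Reagents that add atoms: chloromethyl methyl ether, COCCl
Why: Williamson-type O-alkylation with a hard alkoxymethyl chloride goes on oxygen and not on the ring carbons of the triol; with two equivalents the bis-acetal should be the main component of a statistical mixture and is separated from the mono- and tris-ethers.

Step 2
Reactants: 2 3,5-bis(methoxymethoxy)phenol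
Product: 3 1-(benzyloxy)-3,5-bis(methoxymethoxy)benzene
Conditions: BnBr, K2CO3, DMF, rt
Reagents that add atoms: benzyl bromide, BrCc1ccccc1
Why: Williamson etherification of the one remaining phenol; with two oxygens already capped the ring behaves as an ordinary phenoxide and C-benzylation is not expected.

Step 3
Reactants: 4 4-bromo-2-iodophenol
Product: 5 1-(benzyloxy)-4-bromo-2-iodobenzene
Conditions: BnBr, K2CO3, acetone, reflux
Reagents that add atoms: benzyl bromide, BrCc1ccccc1
Why: Williamson etherification; the aryl C–I and C–Br bonds are inert to K2CO3 and benzyl bromide.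

Step 4
Reactants: 3 1-(benzyloxy)-3,5-bis(methoxymethoxy)benzene; 5 1-(benzyloxy)-4-bromo-2-iodobenzene
Product: 8 5-(benzyloxy)-2-[2-(benzyloxy)-5-bromophenyl]-1,3-bis(methoxymethoxy)benzene, via aryllithium 6 (not isolated), via arylzinc chloride 7 (not isolated)
Conditions: n-BuLi (1.1 equiv), THF, 0 °C; ZnCl2 (1.2 equiv), 0 °C to rt; then 5, Pd(PPh3)4 (5 mol %), THF, 55 °C
Reagents that add atoms: none
Why: Directed ortho-metalation at the C–H flanked by both methoxymethoxy groups (the most acidic ring position, so benzylic deprotonation of the benzyl ether should not compete), transmetalation to zinc and Negishi coupling, in which zerovalent palladium inserts into C–I far faster than into C–Br, so the bromide is kept for step 12.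

Step 5
Reactants: 8 5-(benzyloxy)-2-[2-(benzyloxy)-5-bromophenyl]-1,3-bis(methoxymethoxy)benzene
Product: 9 5-(benzyloxy)-2-[2-(benzyloxy)-5-bromophenyl]benzene-1,3-diol
Conditions: conc. HCl (cat.), MeOH/THF, 50 °C
Reagents that add atoms: none
Why: Acid-catalysed acetal exchange (methanolysis) removes both methoxymethyl groups as dimethoxymethane, while benzyl aryl ethers and the aryl bromide are stable to dilute HCl.

Step 6
Reactants: 9 5-(benzyloxy)-2-[2-(benzyloxy)-5-bromophenyl]benzene-1,3-diol
Product: 10 5-(benzyloxy)-2-[2-(benzyloxy)-5-bromophenyl]-3-methoxyphenol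
Conditions: MeI (1.0 equiv), K2CO3 (1.0 equiv), acetone, rt; unreacted 9 recycled
Reagents that add atoms: iodomethane, CI
Why: Williamson methylation of one of two equivalent phenols with one equivalent each of base and MeI; the mono-ether should be the main product, the dimethyl ether is removed by chromatography and recovered diol is resubmitted.

Step 7
Reactants: 11 4-(acetyloxy)benzoic acid
Product: 14 tert-butyl 3-[4-(acetyloxy)phenyl]-3-oxopropanoate, via acid chloride 12 (not isolated), via acyl Meldrum's acid 13 (not isolated)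
Conditions: (COCl)2, cat. DMF, CH2Cl2, rt; Meldrum's acid, pyridine, CH2Cl2, 0 °C to rt; t-BuOH, toluene, 90 °C
Reagents that add atoms: Meldrum's acid (2,2-dimethyl-1,3-dioxane-4,6-dione), CC1(C)OC(=O)CC(=O)O1; tert-butanol, CC(C)(C)O
Why: C-acylation of Meldrum's acid by the acid chloride, then thermal loss of acetone to an acylketene that tert-butanol traps with decarboxylation (the Meldrum's acid synthesis of β-keto esters); no enolate base is present, so the aryl acetate is not touched.

Step 8
Reactants: 14 tert-butyl 3-[4-(acetyloxy)phenyl]-3-oxopropanoate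
Product: 15 tert-butyl (3R)-3-[4-(acetyloxy)phenyl]-3-hydroxypropanoate
Conditions: [RuCl(p-cymene)((R,R)-TsDPEN)] (1 mol %), HCO2H/Et3N (5:2), EtOAc, rt to 40 °C
Reagents that add atoms: none
Why: Noyori asymmetric transfer hydrogenation of an aryl ketone, in which the (R,R)-diamine catalyst delivers hydride to the face that gives the (R)-carbinol (CH–π contact between the arene ligand and the aryl group in the six-membered transition state), while the weakly acidic formate medium leaves both esters intact.

Step 9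
Reactants: 10 5-(benzyloxy)-2-[2-(benzyloxy)-5-bromophenyl]-3-methoxyphenol; 15 tert-butyl (3R)-3-[4-(acetyloxy)phenyl]-3-hydroxypropanoate
Product: 16 tert-butyl (3S)-3-[4-(acetyloxy)phenyl]-3-{5-(benzyloxy)-2-[2-(benzyloxy)-5-bromophenyl]-3-methoxyphenoxy}propanoate
Conditions: PPh3, DIAD, toluene, 0 °C to rt
Reagents that add atoms: none
Why: Mitsunobu etherification, in which the phenoxide of 10 displaces the alkoxyphosphonium group of 15 by SN2 and so inverts (R) to (S) at the future C2''; the acetate on ring F disfavours ionisation of the benzylic C–O bond, and toluene at low temperature limits elimination to the cinnamate.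

Step 10
Reactants: 16 tert-butyl (3S)-3-[4-(acetyloxy)phenyl]-3-{5-(benzyloxy)-2-[2-(benzyloxy)-5-bromophenyl]-3-methoxyphenoxy}propanoate
Product: 17 (3S)-3-[4-(acetyloxy)phenyl]-3-{5-(benzyloxy)-2-[2-(benzyloxy)-5-bromophenyl]-3-methoxyphenoxy}propanoic acid
Conditions: TFA/CH2Cl2 (1:4), 0 °C to rt; volatiles removed with toluene
Reagents that add atoms: none
Why: Acidolysis of the tert-butyl ester by alkyl–oxygen cleavage (the tert-butyl cation leaves as isobutene); the aryl acetate, the benzyl ethers and the secondary benzylic ether (its cation is disfavoured by the acetoxy group and the β-carboxyl) should survive, and both free ring D carbons are flanked by two alkoxy groups and so resist tert-butylation.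

Step 11
Reactants: 17 (3S)-3-[4-(acetyloxy)phenyl]-3-{5-(benzyloxy)-2-[2-(benzyloxy)-5-bromophenyl]-3-methoxyphenoxy}propanoic acid
Product: 19 4-[(2S)-5-(benzyloxy)-8-[2-(benzyloxy)-5-bromophenyl]-7-methoxy-4-oxochroman-2-yl]phenyl acetate, via mixed trifluoroacetic anhydride 18 (not isolated)
Conditions: (CF3CO)2O (2 equiv), CH2Cl2, 0 °C (to rt only if needed); cold aqueous NaHCO3 quench
Reagents that add atoms: none
Why: TFAA converts the acid into the mixed carboxylic–trifluoroacetic anhydride 18, whose acyl carbon (as the anhydride or the acylium ion it releases) is attacked by C4a'' of ring D, and loss of a proton from the arenium ion gives the aryl ketone and the C4''–C4a'' bond (intramolecular Friedel–Crafts acylation, SEAr). The closest known reaction is the cycloacylation of 3-aryloxypropanoic acids to chroman-4-ones with TFAA or polyphosphoric acid, which for a ring at the level of a benzene-1,3,5-triol triether needs no added Lewis acid. Ring E closes as a six-membered ring by a 6-exo attack on the acyl carbon, the O1''–C2''–C3'' tether delivering it to the arene carbon ortho to the ether oxygen. No stereocentre is formed; C2'' (S) from the Mitsunobu step is carried through, and its retention rests on the acetate of ring F (a poorly stabilised C2'' cation), the absence of a Lewis acid and the low temperature. The step needs C4a'' to react in preference to C6'' and to ring B or ring F: C8'' is blocked by ring B, C6'' is para to O1'' and out of reach of a three-atom tether, ring B would require an eight-membered ring and ring F is deactivated, whereas C4a'' is ortho to two oxygens and para to the third. Intermolecular trifluoroacetylation at C6'' is limited by the small excess of anhydride and by the new ketone deactivating ring D once ring E has closed.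

Step 12
Reactants: 19 4-[(2S)-5-(benzyloxy)-8-[2-(benzyloxy)-5-bromophenyl]-7-methoxy-4-oxochroman-2-yl]phenyl acetate
Product: 20 4-[(2S)-5-(benzyloxy)-8-[2-(benzyloxy)-5-(4,4,5,5-tetramethyl-1,3,2-dioxaborolan-2-yl)phenyl]-7-methoxy-4-oxochroman-2-yl]phenyl acetate
Conditions: B2pin2, PdCl2(dppf) (5 mol %), KOAc, 1,4-dioxane, 85 °C
Reagents that add atoms: bis(pinacolato)diboron, CC1(C)OB(OC1(C)C)B1OC(C)(C)C(C)(C)O1
Why: Miyaura borylation of an aryl bromide with no ortho substituent; KOAc is too weak a base to enolise and open the chromanone or to cleave the acetate.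

Step 13
Reactants: 20 4-[(2S)-5-(benzyloxy)-8-[2-(benzyloxy)-5-(4,4,5,5-tetramethyl-1,3,2-dioxaborolan-2-yl)phenyl]-7-methoxy-4-oxochroman-2-yl]phenyl acetate
Product: 21 {3-[(2S)-2-[4-(acetyloxy)phenyl]-5-(benzyloxy)-7-methoxy-4-oxochroman-8-yl]-4-(benzyloxy)phenyl}boronic acid
Conditions: NaIO4 (3 equiv), 1 M HCl (1 equiv), THF/H2O (4:1), rt
Reagents that add atoms: water, O
Why: Hydrolysis of the pinacol boronate is made irreversible by periodate cleavage of the released pinacol (Malaprade glycol cleavage); the free boronic acid is wanted because pinacol esters transmetalate poorly to cationic palladium, and dilute acid at room temperature spares the acetate and the chromanone.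

Step 14
Reactants: 22 1-(2,4,6-trihydroxyphenyl)ethan-1-one
Product: 23 1-[2,4-bis(benzyloxy)-6-hydroxyphenyl]ethan-1-one
Conditions: BnBr (2.05 equiv), K2CO3, DMF, rt to 50 °C
Reagents that add atoms: benzyl bromide, BrCc1ccccc1
Why: Williamson benzylation of the two phenols that are not tied up in the hydrogen bond to the ketone; one chelated ortho hydroxyl is the least nucleophilic and stays free.

Step 15
Reactants: 23 1-[2,4-bis(benzyloxy)-6-hydroxyphenyl]ethan-1-one
Product: 25 5,7-bis(benzyloxy)-4H-chromen-4-one, via enaminone 24 (not isolated)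
Conditions: Me2NCH(OMe)2, toluene, 95 °C; then 2 M HCl, CH2Cl2, rt
Reagents that add atoms: N,N-dimethylformamide dimethyl acetal, COC(OC)N(C)C
Why: Condensation of the methyl ketone with the amide acetal gives the enaminone, and acid then triggers intramolecular oxa-Michael addition of the phenol and loss of dimethylamine (the enaminone route to chromones).

Step 16
Reactants: 21 {3-[(2S)-2-[4-(acetyloxy)phenyl]-5-(benzyloxy)-7-methoxy-4-oxochroman-8-yl]-4-(benzyloxy)phenyl}boronic acid; 25 5,7-bis(benzyloxy)-4H-chromen-4-one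
Product: 26 4-[(2S)-5-(benzyloxy)-8-{2-(benzyloxy)-5-[(2S)-5,7-bis(benzyloxy)-4-oxochroman-2-yl]phenyl}-7-methoxy-4-oxochroman-2-yl]phenyl acetate
Conditions: Pd(OCOCF3)2 (10 mol %), (R)-4-tert-butyl-2-(pyridin-2-yl)-4,5-dihydrooxazole (12 mol %), NH4PF6 (30 mol %), H2O (5 equiv), ClCH2CH2Cl, 60 °C; 25 in excess (2 equiv)
Reagents that add atoms: none
Why: Conjugate addition of an arylboronic acid to a chromone under cationic palladium/pyridine–oxazoline catalysis (a 1,4-addition of the Hayashi–Miyaura type): transmetalation, enantio-determining insertion of C2=C3 into the aryl–palladium bond and protonolysis of the palladium enolate, with the ligand fixing C2 as (S) whatever the distant C2'' centre; palladium stays divalent, so the benzyl ethers, the acetate and both ketones are untouched.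

Step 17
Reactants: 26 4-[(2S)-5-(benzyloxy)-8-{2-(benzyloxy)-5-[(2S)-5,7-bis(benzyloxy)-4-oxochroman-2-yl]phenyl}-7-methoxy-4-oxochroman-2-yl]phenyl acetate
Product: 27 (2S)-5-(benzyloxy)-8-{2-(benzyloxy)-5-[(2S)-5,7-bis(benzyloxy)-4-oxochroman-2-yl]phenyl}-2-(4-hydroxyphenyl)-7-methoxychroman-4-one
Conditions: HCl (1.25 M in MeOH), MeOH/CH2Cl2, rt
Reagents that add atoms: none
Why: Acid-catalysed transesterification of the aryl acetate to methyl acetate; acid is chosen because base would open the chromanone rings by retro-oxa-Michael reaction and epimerise C2 and C2''.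

Step 18
Reactants: 27 (2S)-5-(benzyloxy)-8-{2-(benzyloxy)-5-[(2S)-5,7-bis(benzyloxy)-4-oxochroman-2-yl]phenyl}-2-(4-hydroxyphenyl)-7-methoxychroman-4-one
Product: 28 (2S)-8-{5-[(2S)-5,7-dihydroxy-4-oxochroman-2-yl]-2-hydroxyphenyl}-5-hydroxy-2-(4-hydroxyphenyl)-7-methoxychroman-4-one
Conditions: H2 (1 atm), 10% Pd/C, EtOAc/MeOH, rt
Reagents that add atoms: none
Why: Hydrogenolysis of the four benzyl aryl ethers over palladium on carbon; the chromanone carbonyls and the cyclic benzylic C2–O and C2''–O bonds are reduced much more slowly, so the reaction is stopped once debenzylation is complete.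

**Compound list**

1 | benzene-1,3,5-triol | Oc1cc(O)cc(O)c1 | starting material
2 | 3,5-bis(methoxymethoxy)phenol | COCOc1cc(O)cc(OCOC)c1 | intermediate
3 | 1-(benzyloxy)-3,5-bis(methoxymethoxy)benzene | COCOc1cc(OCc2ccccc2)cc(OCOC)c1 | intermediate
4 | 4-bromo-2-iodophenol | Oc1ccc(Br)cc1I | starting material
5 | 1-(benzyloxy)-4-bromo-2-iodobenzene | Brc1ccc(OCc2ccccc2)c(I)c1 | intermediate
6 | [4-(benzyloxy)-2,6-bis(methoxymethoxy)phenyl]lithium | [Li]c1c(OCOC)cc(OCc2ccccc2)cc1OCOC | intermediate
7 | [4-(benzyloxy)-2,6-bis(methoxymethoxy)phenyl]zinc chloride | Cl[Zn]c1c(OCOC)cc(OCc2ccccc2)cc1OCOC | intermediate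
8 | 5-(benzyloxy)-2-[2-(benzyloxy)-5-bromophenyl]-1,3-bis(methoxymethoxy)benzene | COCOc1cc(OCc2ccccc2)cc(OCOC)c1-c1cc(Br)ccc1OCc1ccccc1 | intermediate
9 | 5-(benzyloxy)-2-[2-(benzyloxy)-5-bromophenyl]benzene-1,3-diol | Oc1cc(OCc2ccccc2)cc(O)c1-c1cc(Br)ccc1OCc1ccccc1 | intermediate
10 | 5-(benzyloxy)-2-[2-(benzyloxy)-5-bromophenyl]-3-methoxyphenol | COc1cc(OCc2ccccc2)cc(O)c1-c1cc(Br)ccc1OCc1ccccc1 | intermediate
11 | 4-(acetyloxy)benzoic acid | CC(=O)Oc1ccc(cc1)C(=O)O | starting material
12 | 4-(acetyloxy)benzoyl chloride | CC(=O)Oc1ccc(cc1)C(Cl)=O | intermediate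
13 | 4-[(2,2-dimethyl-4,6-dioxo-1,3-dioxan-5-yl)carbonyl]phenyl acetate | CC(=O)Oc1ccc(cc1)C(=O)C1C(=O)OC(C)(C)OC1=O | intermediate
14 | tert-butyl 3-[4-(acetyloxy)phenyl]-3-oxopropanoate | CC(=O)Oc1ccc(cc1)C(=O)CC(=O)OC(C)(C)C | intermediate
15 | tert-butyl (3R)-3-[4-(acetyloxy)phenyl]-3-hydroxypropanoate | O[C@@H](c1ccc(OC(C)=O)cc1)CC(=O)OC(C)(C)C | intermediate
16 | tert-butyl (3S)-3-[4-(acetyloxy)phenyl]-3-{5-(benzyloxy)-2-[2-(benzyloxy)-5-bromophenyl]-3-methoxyphenoxy}propanoate | COc1cc(OCc2ccccc2)cc(O[C@H](c2ccc(OC(C)=O)cc2)CC(=O)OC(C)(C)C)c1-c1cc(Br)ccc1OCc1ccccc1 | intermediate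
17 | (3S)-3-[4-(acetyloxy)phenyl]-3-{5-(benzyloxy)-2-[2-(benzyloxy)-5-bromophenyl]-3-methoxyphenoxy}propanoic acid | COc1cc(OCc2ccccc2)cc(O[C@H](c2ccc(OC(C)=O)cc2)CC(=O)O)c1-c1cc(Br)ccc1OCc1ccccc1 | intermediate
18 | (3S)-3-[4-(acetyloxy)phenyl]-3-{5-(benzyloxy)-2-[2-(benzyloxy)-5-bromophenyl]-3-methoxyphenoxy}propanoic trifluoroacetic anhydride | COc1cc(OCc2ccccc2)cc(O[C@H](c2ccc(OC(C)=O)cc2)CC(=O)OC(=O)C(F)(F)F)c1-c1cc(Br)ccc1OCc1ccccc1 | intermediate
19 | 4-[(2S)-5-(benzyloxy)-8-[2-(benzyloxy)-5-bromophenyl]-7-methoxy-4-oxochroman-2-yl]phenyl acetate | COc1cc(OCc2ccccc2)c2c(c1-c1cc(Br)ccc1OCc1ccccc1)O[C@H](c1ccc(OC(C)=O)cc1)CC2=O | intermediate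
20 | 4-[(2S)-5-(benzyloxy)-8-[2-(benzyloxy)-5-(4,4,5,5-tetramethyl-1,3,2-dioxaborolan-2-yl)phenyl]-7-methoxy-4-oxochroman-2-yl]phenyl acetate | COc1cc(OCc2ccccc2)c2c(c1-c1cc(B3OC(C)(C)C(C)(C)O3)ccc1OCc1ccccc1)O[C@H](c1ccc(OC(C)=O)cc1)CC2=O | intermediate
21 | {3-[(2S)-2-[4-(acetyloxy)phenyl]-5-(benzyloxy)-7-methoxy-4-oxochroman-8-yl]-4-(benzyloxy)phenyl}boronic acid | COc1cc(OCc2ccccc2)c2c(c1-c1cc(B(O)O)ccc1OCc1ccccc1)O[C@H](c1ccc(OC(C)=O)cc1)CC2=O | intermediate
22 | 1-(2,4,6-trihydroxyphenyl)ethan-1-one | CC(=O)c1c(O)cc(O)cc1O | starting material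
23 | 1-[2,4-bis(benzyloxy)-6-hydroxyphenyl]ethan-1-one | CC(=O)c1c(O)cc(OCc2ccccc2)cc1OCc1ccccc1 | intermediate
24 | (2E)-1-[2,4-bis(benzyloxy)-6-hydroxyphenyl]-3-(dimethylamino)prop-2-en-1-one | CN(C)/C=C/C(=O)c1c(O)cc(OCc2ccccc2)cc1OCc1ccccc1 | intermediate
25 | 5,7-bis(benzyloxy)-4H-chromen-4-one | O=c1ccoc2cc(OCc3ccccc3)cc(OCc3ccccc3)c12 | intermediate
26 | 4-[(2S)-5-(benzyloxy)-8-{2-(benzyloxy)-5-[(2S)-5,7-bis(benzyloxy)-4-oxochroman-2-yl]phenyl}-7-methoxy-4-oxochroman-2-yl]phenyl acetate | COc1cc(OCc2ccccc2)c2c(c1-c1cc([C@@H]3CC(=O)c4c(OCc5ccccc5)cc(OCc5ccccc5)cc4O3)ccc1OCc1ccccc1)O[C@H](c1ccc(OC(C)=O)cc1)CC2=O | intermediate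
27 | (2S)-5-(benzyloxy)-8-{2-(benzyloxy)-5-[(2S)-5,7-bis(benzyloxy)-4-oxochroman-2-yl]phenyl}-2-(4-hydroxyphenyl)-7-methoxychroman-4-one | COc1cc(OCc2ccccc2)c2c(c1-c1cc([C@@H]3CC(=O)c4c(OCc5ccccc5)cc(OCc5ccccc5)cc4O3)ccc1OCc1ccccc1)O[C@H](c1ccc(O)cc1)CC2=O | intermediate
28 | (2S)-8-{5-[(2S)-5,7-dihydroxy-4-oxochroman-2-yl]-2-hydroxyphenyl}-5-hydroxy-2-(4-hydroxyphenyl)-7-methoxychroman-4-one | COc1cc(O)c2c(c1-c1cc([C@@H]3CC(=O)c4c(O)cc(O)cc4O3)ccc1O)O[C@H](c1ccc(O)cc1)CC2=O | target

**Step count and risk**

Total steps: 18. Longest linear sequence: 13 steps (steps 1, 2, 4, 5, 6, 9, 10, 11, 12, 13, 16, 17, 18, from benzene-1,3,5-triol).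

Steps most likely to fail:

Step 11 (key step). The risk is acid-induced ionisation of the C2''–O1'' bond in the mixed anhydride or in the product, which would erode the configuration at C2'' or eliminate the phenol to leave a cinnamic acid; trifluoroacetylation at C6'' before ring closure is a second risk. The fallback keeps the tethered cycloacylation but runs it on a substrate without a stereocentre and sets C2'' afterwards under catalyst control. It sets out from phenol 10: its sodium salt (NaH, THF) opens β-propiolactone at the alkyl carbon to give 3-{5-(benzyloxy)-2-[2-(benzyloxy)-5-bromophenyl]-3-methoxyphenoxy}propanoic acid F1; TFAA in CH2Cl2 closes this to 5-(benzyloxy)-8-[2-(benzyloxy)-5-bromophenyl]-7-methoxychroman-4-one F2; IBX in DMSO at 70 °C dehydrogenates it to 5-(benzyloxy)-8-[2-(benzyloxy)-5-bromophenyl]-7-methoxy-4H-chromen-4-one F3; addition of [4-(acetyloxy)phenyl]boronic acid with Pd(OCOCF3)2 and the (R)-pyridine–oxazoline ligand of step 16 then gives 19, where the route is rejoined.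

Step 9. The risk is elimination of the activated β-hydroxy ester to the cinnamate instead of substitution, slow reaction of the ortho-arylated phenol, and partial loss of inversion through an ion pair. The fallback masks the carboxyl group as a vinyl group so that no acidic α-hydrogen is present during the Mitsunobu reaction. It sets out from phenol 10 and commercial 4-formylphenyl acetate: Brown allylation with (+)-B-allyldiisopinocampheylborane (the antipode expected to give (R)-1-arylbut-3-en-1-ols; ethanolamine work-up) gives 4-[(1R)-1-hydroxybut-3-en-1-yl]phenyl acetate F4; Mitsunobu coupling with 10 (PPh3, DIAD, toluene) gives with inversion 4-[(1S)-1-{5-(benzyloxy)-2-[2-(benzyloxy)-5-bromophenyl]-3-methoxyphenoxy}but-3-en-1-yl]phenyl acetate F5; Lemieux–Johnson cleavage (OsO4 cat., NaIO4, 2,6-lutidine, dioxane/H2O) gives 4-[(1S)-1-{5-(benzyloxy)-2-[2-(benzyloxy)-5-bromophenyl]-3-methoxyphenoxy}-3-oxopropyl]phenyl acetate F6; Pinnick oxidation (NaClO2, NaH2PO4, 2-methylbut-2-ene, t-BuOH/H2O) then gives acid 17, where the route is rejoined.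

Step 16. The risk is slow insertion of the electron-rich 5,7-bis(benzyloxy)chromone into the aryl–palladium bond, so that protodeboronation and homocoupling consume boronic acid 21, together with weaker facial control on a large aryl group. The fallback changes the acceptor to an electron-poorer one and moves the ring A protecting groups to the acetate level. It sets out from 21 and commercial 5,7-dihydroxy-4H-chromen-4-one: acetylation (Ac2O, pyridine) gives 4-oxo-4H-chromene-5,7-diyl diacetate F7; the same palladium/(R)-ligand addition of 21 should give (2S)-2-{3-[(2S)-2-[4-(acetyloxy)phenyl]-5-(benzyloxy)-7-methoxy-4-oxochroman-8-yl]-4-(benzyloxy)phenyl}-4-oxochroman-5,7-diyl diacetate F8; HCl in MeOH removes all three acetates to give (2S)-5-(benzyloxy)-8-{2-(benzyloxy)-5-[(2S)-5,7-dihydroxy-4-oxochroman-2-yl]phenyl}-2-(4-hydroxyphenyl)-7-methoxychroman-4-one F9; hydrogenolysis (H2, 10% Pd/C) of the two remaining benzyl ethers then gives target 28, where the route is rejoined.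

**Further compounds**

F1 | step 11 | 3-{5-(benzyloxy)-2-[2-(benzyloxy)-5-bromophenyl]-3-methoxyphenoxy}propanoic acid | COc1cc(OCc2ccccc2)cc(OCCC(=O)O)c1-c1cc(Br)ccc1OCc1ccccc1
F2 | step 11 | 5-(benzyloxy)-8-[2-(benzyloxy)-5-bromophenyl]-7-methoxychroman-4-one | COc1cc(OCc2ccccc2)c2c(c1-c1cc(Br)ccc1OCc1ccccc1)OCCC2=O
F3 | step 11 | 5-(benzyloxy)-8-[2-(benzyloxy)-5-bromophenyl]-7-methoxy-4H-chromen-4-one | COc1cc(OCc2ccccc2)c2c(c1-c1cc(Br)ccc1OCc1ccccc1)occc2=O
F4 | step 9 | 4-[(1R)-1-hydroxybut-3-en-1-yl]phenyl acetate | O[C@@H](c1ccc(OC(C)=O)cc1)CC=C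
F5 | step 9 | 4-[(1S)-1-{5-(benzyloxy)-2-[2-(benzyloxy)-5-bromophenyl]-3-methoxyphenoxy}but-3-en-1-yl]phenyl acetate | COc1cc(OCc2ccccc2)cc(O[C@H](c2ccc(OC(C)=O)cc2)CC=C)c1-c1cc(Br)ccc1OCc1ccccc1
F6 | step 9 | 4-[(1S)-1-{5-(benzyloxy)-2-[2-(benzyloxy)-5-bromophenyl]-3-methoxyphenoxy}-3-oxopropyl]phenyl acetate | COc1cc(OCc2ccccc2)cc(O[C@H](c2ccc(OC(C)=O)cc2)CC=O)c1-c1cc(Br)ccc1OCc1ccccc1
F7 | step 16 | 4-oxo-4H-chromene-5,7-diyl diacetate | CC(=O)Oc1cc(OC(C)=O)c2c(c1)occc2=O
F8 | step 16 | (2S)-2-{3-[(2S)-2-[4-(acetyloxy)phenyl]-5-(benzyloxy)-7-methoxy-4-oxochroman-8-yl]-4-(benzyloxy)phenyl}-4-oxochroman-5,7-diyl diacetate | COc1cc(OCc2ccccc2)c2c(c1-c1cc([C@@H]3CC(=O)c4c(OC(C)=O)cc(OC(C)=O)cc4O3)ccc1OCc1ccccc1)O[C@H](c1ccc(OC(C)=O)cc1)CC2=O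
F9 | step 16 | (2S)-5-(benzyloxy)-8-{2-(benzyloxy)-5-[(2S)-5,7-dihydroxy-4-oxochroman-2-yl]phenyl}-2-(4-hydroxyphenyl)-7-methoxychroman-4-one | COc1cc(OCc2ccccc2)c2c(c1-c1cc([C@@H]3CC(=O)c4c(O)cc(O)cc4O3)ccc1OCc1ccccc1)O[C@H](c1ccc(O)cc1)CC2=O
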